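## Retrosynthetic overview

1. Cut C12–C13 last: a neopentyl organometallic on the oxanorbornane core plus (S)-2-bromo-3-chloro-3-methylbutyl triflate, made from prenol by catalytic enantioselective bromochlorination (sets C14).
2. The C3 vinyl carbinol comes from an (E)-allylic alcohol by Sharpless epoxidation, then iodide formation and zinc reductive opening.
3. The 7-oxabicyclo[2.2.1]heptane comes from one biomimetic epoxy-olefin cyclization: the carbocycle (C6–C11 bond) forms first, then the C10 oxygen closes the bridge onto C7.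
4. The cyclization substrate comes from (E,E)-farnesyl acetate by SeO2 oxidation at C12, Sharpless epoxidation (sets C10/C11) and OH→Cl exchange; the chloride is carried as the latent C12 nucleophile.

Assumptions: biogenetic numbering is used (C1=C2 vinyl, C3 carbinol, ring C6–C11 with O bridging C7/C10, C14 = CHBr, C15 = CMe2Cl); the target is (3S,6S,7R,10S,11S,14S). Both enantiomers of the bromochlorination ligand are taken as available, and the one giving the (S)-bromochloride is used.

## Route

**Step 1**
Reactants: 1, prenol (3-methylbut-2-en-1-ol)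
Product: 2, (S)-2-bromo-3-chloro-3-methylbutan-1-ol
Conditions: NBS, ClTi(OiPr)3, chiral tridentate Schiff-base ligand (20 mol %), hexanes, −20 °C
Reagents that add atoms: NBS, O=C1CCC(=O)N1Br (Br); ClTi(OiPr)3, CC(C)O[Ti](Cl)(OC(C)C)OC(C)C (Cl)
Why: Ti-alkoxide-directed catalytic enantioselective bromochlorination of an allylic alcohol; the ligand controls the bromonium face (sets C14 as S) and chloride opens at the tertiary carbon (Markovnikov), so Br ends on C2 and Cl on C3.

**Step 2**
Reactants: 2
Product: 3, (S)-2-bromo-3-chloro-3-methylbutyl trifluoromethanesulfonate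
Conditions: Tf2O, 2,6-lutidine, CH2Cl2, −78 °C; used immediately
Reagents that add atoms: Tf2O, O=S(=O)(OS(=O)(=O)C(F)(F)F)C(F)(F)F
Why: Simple O-sulfonylation of the primary alcohol; the stereocenter is not involved.

**Step 3**
Reactants: 4, (2E,6E)-farnesyl acetate
Product: 5, (2E,6E,10E)-12-hydroxyfarnesyl acetate
Conditions: SeO2 (cat.), t-BuOOH, salicylic acid (cat.), CH2Cl2, rt; then NaBH4, EtOH, 0 °C (returns over-oxidised enal)
Reagents that add atoms: t-BuOOH, CC(C)(C)OO (with SeO2, O=[Se]=O)
Why: Riley-type allylic oxidation (ene / [2,3]-shift) is selective for the (E)-methyl of the terminal, most electron-rich trisubstituted olefin.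

**Step 4**
Reactants: 5
Product: 6, (2E,6E)-(10S,11S)-10,11-epoxy-12-hydroxyfarnesyl acetate
Conditions: Ti(OiPr)4, L-(+)-DET, t-BuOOH, 4 Å MS, CH2Cl2, −20 °C
Reagents that add atoms: t-BuOOH, CC(C)(C)OO
Why: Sharpless asymmetric epoxidation touches only the allylic-alcohol olefin; L-(+)-tartrate gives the (2S,3S)-type epoxy alcohol, setting C10 (S) and C11.

**Step 5**
Reactants: 6
Product: 7, (2E,6E)-(10S,11R)-12-chloro-10,11-epoxyfarnesyl acetate (same geometry as 6; descriptor changes with CH2Cl priority)
Conditions: PPh3, CCl4, NaHCO3, reflux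
Reagents that add atoms: CCl4, ClC(Cl)(Cl)Cl
Why: Appel chlorination at the primary carbinol (SN2 on the alkoxyphosphonium) leaves the buffered epoxide and allylic acetate intact and replaces a participating OH by an inert, non-basic CH2Cl handle.

**Step 6**
Reactants: 7
Product: 8, (2E)-5-[(1R,2S,3S,4S)-3-(chloromethyl)-1,3-dimethyl-7-oxabicyclo[2.2.1]heptan-2-yl]-3-methylpent-2-en-1-yl acetate
Conditions: BF3·OEt2 (1.2–1.5 equiv), CH2Cl2, −78 → −20 °C
Reagents that add atoms: none (isomerisation)
Why: Biomimetic epoxy-olefin cyclization: the 6,7-olefin attacks C11 anti to the epoxide C–O bond (inversion at C11, C10 retained) through a chair transition state, so the (E)-olefin and trans-epoxide geometries set C6 and C11, and the Lewis-acid-bound C10 oxygen then captures the C7 cation to close the bridge (sets C7); the acetate-deactivated 2,3-olefin stays out.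

**Step 7**
Reactants: 8
Product: 9, (2E)-5-[(1R,2S,3S,4S)-3-(chloromethyl)-1,3-dimethyl-7-oxabicyclo[2.2.1]heptan-2-yl]-3-methylpent-2-en-1-ol
Conditions: K2CO3, MeOH, rt
Reagents that add atoms: none
Why: Mild transesterification frees the allylic alcohol; the neopentyl chloride and bridged ether are inert.

**Step 8**
Reactants: 9
Product: 10, [(2S,3S)-3-{2-[(1R,2S,3S,4S)-3-(chloromethyl)-1,3-dimethyl-7-oxabicyclo[2.2.1]heptan-2-yl]ethyl}-3-methyloxiran-2-yl]methanol
Conditions: Ti(OiPr)4, L-(+)-DET, t-BuOOH, 4 Å MS, CH2Cl2, −20 °C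
Reagents that add atoms: t-BuOOH, CC(C)(C)OO
Why: Reagent-controlled Sharpless asymmetric epoxidation of a geraniol-type allylic alcohol gives the (2S,3S)-epoxide, fixing the C3–O stereocenter (S) far from the ring stereocenters.

**Step 9**
Reactants: 10
Product: 11, (2R,3S)-2-(iodomethyl)-3-methyl-3-{2-[(1R,2S,3S,4S)-3-(chloromethyl)-1,3-dimethyl-7-oxabicyclo[2.2.1]heptan-2-yl]ethyl}oxirane
Conditions: I2, PPh3, imidazole, CH2Cl2, 0 °C
Reagents that add atoms: I2, II
Why: Appel-type iodination of the primary epoxy carbinol (SN2 at CH2 only; no stereocenter touched).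

**Step 10**
Reactants: 11
Product: 12, (3S)-5-[(1R,2S,3S,4S)-3-(chloromethyl)-1,3-dimethyl-7-oxabicyclo[2.2.1]heptan-2-yl]-3-methylpent-1-en-3-ol
Conditions: Zn dust, AcOH (cat.), EtOH, rt → 40 °C
Reagents that add atoms: none
Why: Zinc-mediated reductive β-elimination of the iodo-epoxide gives the tertiary vinyl carbinol with the C3–O bond, and hence the (S) configuration, retained; the unactivated neopentyl chloride does not react.

**Step 11**
Reactants: 12 and 3
Product: 13, (3S)-5-[(1R,2S,3S,4S)-3-[(3S)-3-bromo-4-chloro-4-methylpentyl]-1,3-dimethyl-7-oxabicyclo[2.2.1]heptan-2-yl]-3-methylpent-1-en-3-ol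
Conditions: n-BuLi (1.0 equiv), THF, −78 °C; LiDBB (2.1 equiv, titrated to endpoint), −78 °C; MgBr2·OEt2; Li2CuCl4 (10 mol %), 3 (2 equiv), −78 → −20 °C
Reagents that add atoms: none beyond triflate 3
Why: Reductive lithiation of the neopentyl chloride on the pre-formed alkoxide, transmetalation, and Cu-catalysed sp3–sp3 (Kochi-type) displacement of the primary triflate forge C12–C13 without touching C14 or the secondary bromide/tertiary chloride at low temperature.

## Compound list

1 | prenol | CC(C)=CCO | starting material
2 | (S)-2-bromo-3-chloro-3-methylbutan-1-ol | OC[C@H](Br)C(C)(C)Cl | intermediate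
3 | (S)-2-bromo-3-chloro-3-methylbutyl triflate | O=S(=O)(OC[C@H](Br)C(C)(C)Cl)C(F)(F)F | intermediate
4 | (2E,6E)-farnesyl acetate | CC(=O)OC/C=C(\C)CC/C=C(\C)CCC=C(C)C | starting material
5 | (2E,6E,10E)-12-hydroxyfarnesyl acetate | CC(=O)OC/C=C(\C)CC/C=C(\C)CC/C=C(\C)CO | intermediate
6 | (10S,11S)-10,11-epoxy-12-hydroxyfarnesyl acetate | CC(=O)OC/C=C(\C)CC/C=C(\C)CC[C@@H]1O[C@@]1(C)CO | intermediate
7 | (10S,11R)-12-chloro-10,11-epoxyfarnesyl acetate | CC(=O)OC/C=C(\C)CC/C=C(\C)CC[C@@H]1O[C@@]1(C)CCl | intermediate
8 | oxanorbornane allylic acetate (chloromethyl core) | CC(=O)OC/C=C(\C)CC[C@H]1[C@](C)(CCl)[C@@H]2CC[C@@]1(C)O2 | intermediate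
9 | oxanorbornane (E)-allylic alcohol | OC/C=C(\C)CC[C@H]1[C@](C)(CCl)[C@@H]2CC[C@@]1(C)O2 | intermediate
10 | (2S,3S)-epoxy alcohol | OC[C@@H]1O[C@@]1(C)CC[C@H]2[C@](C)(CCl)[C@@H]3CC[C@@]2(C)O3 | intermediate
11 | (2R,3S)-epoxy iodide | IC[C@@H]1O[C@@]1(C)CC[C@H]2[C@](C)(CCl)[C@@H]3CC[C@@]2(C)O3 | intermediate
12 | (3S)-vinyl carbinol with chloromethyl core | C=C[C@@](C)(O)CC[C@H]1[C@](C)(CCl)[C@@H]2CC[C@@]1(C)O2 | intermediate
13 | (3S)-5-[(1R,2S,3S,4S)-3-[(3S)-3-bromo-4-chloro-4-methylpentyl]-1,3-dimethyl-7-oxabicyclo[2.2.1]heptan-2-yl]-3-methylpent-1-en-3-ol | C=C[C@@](C)(O)CC[C@H]1[C@](C)(CC[C@H](Br)C(C)(C)Cl)[C@@H]2CC[C@@]1(C)O2 | target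

## Summary

Total steps: 11. Longest linear sequence: 9 (farnesyl acetate 4 → 13, Steps 3–11); the triflate arm is 2 steps.

Stereocenters: C14 is set in Step 1; C10 and C11 in Step 4 (C11 inverted in Step 6); C6 and C7 in Step 6; C3 in Step 8 (retained in Step 10). Minor-enantiomer carry-over from Steps 1, 4 and 8 ends up as separable diastereomers of 13.

Steps most likely to fail:

1. **Step 6 (cyclization/etherification).** The CH2Cl-deactivated epoxide may open sluggishly, and proton loss or bicyclization through the 2,3-olefin can compete with ether closure. Fallback: separate the two bond formations. Carry C12 as a silyl ether, run the Lewis-acid cyclization to the monocyclic alkenols (proton-loss termination), close the C7–O–C10 bridge by Hg(OTf)2 oxymercuration/NaBH4, then convert C12-OSi to the halide.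
2. **Step 11 (reductive lithiation and Cu-catalysed coupling with a β-bromo triflate).** Elimination of the triflate, halogen–metal exchange or incomplete lithiation are all possible. Fallback: attach a plain prenyl terminus to C12 instead (same organometallic with prenyl bromide), then create C14 by reagent control: Sharpless dihydroxylation of the 14,15-olefin, conversion to the epoxide/bromohydrin, and tertiary OH→Cl through a stereospecific bromonium (neighbouring-group) substitution.
3. **Step 5 (Appel chlorination next to the fully substituted epoxide carbon).** Fallback: abandon the chloride handle. Protect C12-OH as a TBS ether through the cyclization, then after Step 10 unmask it, make the neopentyl iodide (Tf2O, then NaI), and generate the C12 nucleophile by t-BuLi iodine–lithium exchange for the final coupling.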